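The data stem from a simulated flask on assumed constants; noise was put on by code.

Start from early times: in the west run, with coupling partner fed onto substrate and free catalyst, the product share rises by 0.00830 s⁻¹ around 12.5%. Around 28.6% it rises by 0.00360 s⁻¹, a fall by a factor of 2.31.

| setting | west | flask |
|---|---|---|
| substrate | 0.092 M | 0.092 M |
| coupling partner | 0.90 equiv (fed, over 0.80 s) | 0.600 equiv (fed, over 0.80 s) |
| free catalyst | 4.1 mol% | 4.1 mol% |
| remark | run made earlier; the fed solution adds 0.10 times the starting volume | the fed solution adds 0.10 times the starting volume |
| time |  | 8.0 min |

- west (time / s: product / %): 10.0: 8.4; 20.0: 16.7; 30.0: 22.4; 40.0: 26.8; 50.0: 30.4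

(each reading ± 0.5 percentage points)

- charges are per starting volume, the dose included; the dosed solution carries all of it
- the numbers in the tables scatter with a standard deviation of 0.5 percentage points
- steps that have been proposed: catalyst intermediate B <-> free catalyst + product; substrate + catalyst intermediate A <-> catalyst intermediate B; coupling partner + free catalyst <-> catalyst intermediate A
- the reaction counts as stopped when no species that holds the substrate changes by six tenths of a point or more over the second half of the time

1. which holds at 8.0 min: what has brought the reaction to rest, or that it has not come to rest (forward and back rates have come level / the coupling partner has run out first / all of the substrate has reacted / no working catalyst is left / it is still moving)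
2. the product standing at 8.0 min, as a percentage of the substrate charged

The proposed steps can all run back, so try this for the west run: net rate = k × (substrate share × partner share − q × product share), with shares taken on the substrate charge. Your two rates give q = 0.625. Dividing out the diluted substrate concentration c gives the level constant K = 1/(qc), the equilibrium constant: product over substrate times partner at rest, read here as 19.1 M⁻¹.

This flask has the same c and loading, so I carry q and k over to it. Its partner charge caps product at 60.0%, but my reckoning with K levels it at 31.4%, lower, so the level comes before the cap. I reckon the time constant of the approach to that level at about 45.2 s, and the asked time is about ten times that.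

The forecast: forward and back rates have come level, at 33%, above my figure: “this is a judgement call, and I lean to equilibrium”.

The flask gives: forward and back rates have come level, at 33.7%.

    catalyst intermediate B ⇌ free catalyst + product (K = 0.280 M, k = 150 s⁻¹)
    substrate + catalyst intermediate A ⇌ catalyst intermediate B (K = 14.0 M⁻¹, k = 10.0 M⁻¹ s⁻¹)
    coupling partner + free catalyst ⇌ catalyst intermediate A (K = 6.10 M⁻¹, k = 2100 M⁻¹ s⁻¹)

This flask stands at 33.7% against the 31.4% reckoned from K = 19.1 M⁻¹, with 66% of its substrate and 43% of its coupling partner still unbound. In a neighbour flask with 0.23 M of substrate, the same K reckons 41.9%, and that flask stands at 43.2%. Back in this flask, the largest change over the second half of the time is 0.25 percentage points. Waiting makes no difference: at ten times the time, 80.0 min, the product reads 33.7%.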